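**Assumption:** (2S)-steppogenin (7,2',4'-trihydroxyflavanone), a natural (2S)-flavanone sold by natural-product suppliers, is taken as the chiral starting material. The ring stereocentres arise in the photochemical step. The resulting C2-based diastereomers are separated by preparative HPLC, with the (2S) centre as the internal reference.

## Retrosynthesis
1. Target **11** comes from a formal [4+2] between the 2,2',4,4'-tetrahydroxychalcone **10** and the aryl-diene flavanone **7**. This is the only ring formed, and it is formed last, in the photochemical step.
2. Diene **7** comes from a Suzuki coupling of the B-ring iodide **3** with the (E)-dienyl-Bpin **6**.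
3. Iodide **3** comes from regioselective iodination of (2S)-steppogenin **1**, which already carries the flavanone ring and the C2 stereocentre.
4. Chalcone **10** comes from a Claisen–Schmidt condensation of **8** and **9**. Boronate **6** comes from hydroboration of enyne **4**.

## Route

**Step 1**
Reactants: **1** (2S)-steppogenin; **2** N-iodosuccinimide
Product: **3** (2S)-5'-iodosteppogenin
Conditions: NIS (1.0 equiv), MeCN, –30 → 0 °C, dark, 1 h
Reagents that add atoms: NIS, O=C1CCC(=O)N1I (adds I)
Why: Electrophilic aromatic iodination (SEAr) goes to the B-ring position that is ortho to 4'-OH and para to 2'-OH, the most electron-rich site, because the A ring is deactivated by the C4 ketone; no base is used, so C2 is not touched.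

**Step 2**
Reactants: **4** 2-methylbut-1-en-3-yne; **5** pinacolborane
Product: **6** (E)-2-(3-methylbuta-1,3-dien-1-yl)-4,4,5,5-tetramethyl-1,3,2-dioxaborolane
Conditions: HBpin (1.1 equiv), Cp2Zr(H)Cl (10 mol%), neat, sealed tube, 25 °C, 12 h
Reagents that add atoms: HBpin, [H]B1OC(C)(C)C(C)(C)O1 (adds Bpin)
Why: Zr-catalysed alkyne hydroboration is anti-Markovnikov and syn, and it leaves the 1,1-disubstituted alkene untouched, giving the (E)-dienylboronate.

**Step 3**
Reactants: **3**; **6** (1.5 equiv)
Product: **7** (2S)-5'-[(E)-3-methylbuta-1,3-dien-1-yl]steppogenin
Conditions: XPhos Pd G2 (5 mol%), 0.5 M aq K3PO4 (3 equiv), THF, 40 °C, 1 h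
Reagents that add atoms: none
Why: Suzuki–Miyaura coupling of an aryl iodide is fast at low temperature under these conditions, and the short, mild exposure limits flavanone ring-opening and racemisation at C2.

**Step 4**
Reactants: **8** 2,4-dihydroxybenzaldehyde; **9** 2,4-dihydroxyacetophenone
Product: **10** (E)-2,2',4,4'-tetrahydroxychalcone
Conditions: 50% aq KOH, EtOH, 25 → 50 °C, 24 h; then 2 M HCl to pH 2
Reagents that add atoms: none
Why: Claisen–Schmidt aldol condensation gives the thermodynamically favoured E-enone; the phenols do not need protection because the dianion still condenses.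

**Step 5**
Reactants: **7**; **10** (2 equiv)
Product: **11** guangsangon N
Conditions: Ir(dF(CF3)ppy)2(dtbbpy)PF6 (1 mol%), MeCN/HFIP 9:1, blue LEDs (450 nm), 25 °C, degassed, 24 h; then prep-HPLC
Reagents that add atoms: none
Why: Photochemical energy-transfer [4+2] with the (2S) centre carried through.
- Proposed new method: the triplet sensitiser excites chalcone **10** to a twisted triplet.
- Its benzylic β-radical adds to the CH2 terminus of the s-cis 2-methyl-1-aryl diene in **7**, forming a triplet 1,6-diradical (an α-keto radical and an aryl-stabilised allyl radical).
- After intersystem crossing, chair-like closure at the aryl-bearing allyl terminus forms the cyclohexene (closure at the tertiary Me-bearing terminus would give a vinylcyclobutane and is hindered).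
- The closure places the 3-aryl, 4-aroyl and 5-aryl groups all equatorial, giving the trans,trans (exo-type) relative configuration of the target. The α-aroyl centre can equilibrate, which further favours this isomer.
- The closest known reactions are energy-transfer enone–alkene photocycloaddition and the Morus-type Diels–Alder of chalcones with dehydroprenyl dienes.
- The two diastereomers (differing in the ring configuration relative to the fixed 2S centre) are separated by HPLC, and the (2S) centre is unchanged under these neutral, non-basic conditions.

## Compound list
1 | (2S)-steppogenin | Oc1ccc([C@@H]2CC(=O)c3ccc(O)cc3O2)c(O)c1 | starting material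
2 | N-iodosuccinimide | O=C1CCC(=O)N1I | starting material
3 | (2S)-5'-iodosteppogenin | Oc1c(I)cc([C@@H]2CC(=O)c3ccc(O)cc3O2)c(O)c1 | intermediate
4 | 2-methylbut-1-en-3-yne | C=C(C)C#C | starting material
5 | pinacolborane | [H]B1OC(C)(C)C(C)(C)O1 | starting material
6 | (E)-3-methylbuta-1,3-dienyl-Bpin | C=C(C)/C=C/B1OC(C)(C)C(C)(C)O1 | intermediate
7 | (2S)-5'-[(E)-3-methylbutadienyl]steppogenin | C=C(C)/C=C/c1cc([C@@H]2CC(=O)c3ccc(O)cc3O2)c(O)cc1O | intermediate
8 | 2,4-dihydroxybenzaldehyde | O=Cc1ccc(O)cc1O | starting material
9 | 2,4-dihydroxyacetophenone | CC(=O)c1ccc(O)cc1O | starting material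
10 | (E)-2,2',4,4'-tetrahydroxychalcone | O=C(/C=C/c1ccc(O)cc1O)c1ccc(O)cc1O | intermediate
11 | guangsangon N | CC1=C[C@@H](c2cc([C@@H]3CC(=O)c4ccc(O)cc4O3)c(O)cc2O)[C@H](C(=O)c2ccc(O)cc2O)[C@@H](c2ccc(O)cc2O)C1 | target

**Total steps:** 5. **Longest linear sequence:** 3 (1 → 3 → 7 → 11).

## Three steps most likely to fail
1. **Step 5 (proposed new energy-transfer [4+2]).** The chalcone triplet may decay by twisting or E/Z isomerisation, or the reaction may give the [2+2] vinylcyclobutane.
   - Fallback (known chemistry): protect the phenols of **7** and **10** as MOM ethers, run the known thermal or Lewis-acid Morus-type Diels–Alder, separate the exo-type adduct by HPLC, then remove MOM with HCl/MeOH.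
2. **Step 3 (Suzuki on the free-phenol flavanone).** Aqueous phosphate may ring-open and racemise C2.
   - Fallback: Stille coupling of **3** with the (E)-dienylstannane under neutral conditions (Pd2dba3, AsPh3, CuI, DMF).
3. **Step 1 (regioselective iodination).** Iodination may also occur at B-ring C3' or A-ring C6/C8.
   - Fallback: ortho-formylation of **1** (MgCl2, Et3N, paraformaldehyde), then Wittig olefination with the methallyl-phosphonium ylide to install the same (E)-dienyl group directly.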